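## Retrosynthetic overview
1. The target comes from one reductive global unmasking of a 5,7-di-O-benzyl flavonol whose 3',4'-sulfates are masked as neutral trichloroethyl (TCE) diesters. The sulfur is placed on the B-ring building block before coupling, so no flavonol phenols ever need to be differentiated.
2. Ring C is the only ring formed (rings A and B are bought). It closes by O1–C2 cyclodehydration of an o-hydroxyaryl 2-hydroxy-1,3-diketone.
3. The key disconnection is C2–C3. This 1,2-dioxygenated pair is split into two aldehyde carbons: the B-ring benzaldehyde acts as a carbene-bound aroyl anion (Breslow intermediate) and attacks the formyl carbon of an A-ring arylglyoxal. Coupling and ring closure run in one flask.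
4. The aldehyde comes from protocatechualdehyde and Cl3CCH2OSO2Cl. The glyoxal comes from phloroacetophenone by selective dibenzylation and Riley oxidation.

Assumption: the target is planar and has no stereogenic element, so it is one achiral compound and no configuration has to be set. It is delivered in the fully protonated bis(hydrogen sulfate) form as drawn.

## Route

Step 1
Reactants: 1 3,4-dihydroxybenzaldehyde; 2 2,2,2-trichloroethyl chlorosulfate
Product: 3 3,4-bis{[(2,2,2-trichloroethoxy)sulfonyl]oxy}benzaldehyde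
Conditions: 2 (2.6 equiv), Et3N (3 equiv), DMAP (20 mol %), THF, 0 → 23 °C
Reagents that add atoms: 2,2,2-trichloroethyl chlorosulfate, ClS(=O)(=O)OCC(Cl)(Cl)Cl
Why: DMAP-catalysed O-sulfonylation of both catechol oxygens gives neutral, chromatographable sulfate diesters; this reagent is known to sulfate catechol-type flavonoids fully, excess reagent outruns closure to the cyclic catechol sulfate, and the 3',4' regiochemistry is fixed from here on.

Step 2
Reactants: 4 2',4',6'-trihydroxyacetophenone; 5 benzyl bromide
Product: 6 1-[2,4-bis(benzyloxy)-6-hydroxyphenyl]ethan-1-one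
Conditions: BnBr (2.1 equiv), K2CO3 (2.2 equiv), acetone, reflux
Reagents that add atoms: benzyl bromide, BrCc1ccccc1
Why: In this Williamson etherification the para OH and one ortho OH are alkylated, while the remaining ortho OH is chelated to the acetyl carbonyl, is much less nucleophilic, and stays free as the future ring oxygen O1.

Step 3
Reactants: 6 1-[2,4-bis(benzyloxy)-6-hydroxyphenyl]ethan-1-one
Product: 7 2-[2,4-bis(benzyloxy)-6-hydroxyphenyl]-2-oxoacetaldehyde (arylglyoxal, handled as its hydrate and dried azeotropically with toluene before use)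
Conditions: SeO2 (1.3 equiv), 1,4-dioxane/H2O 30:1, 95 °C; hot filtration
Reagents that add atoms: selenium dioxide, O=[Se]=O
Why: Riley oxidation of an aryl methyl ketone proceeds through the enol selenite ester and stops at the arylglyoxal in aqueous dioxane, and it is established for o-hydroxy- and polyalkoxy-acetophenones.

Step 4
Reactants: 3 3,4-bis{[(2,2,2-trichloroethoxy)sulfonyl]oxy}benzaldehyde; 7 2-[2,4-bis(benzyloxy)-6-hydroxyphenyl]-2-oxoacetaldehyde
Product: 9 5,7-bis(benzyloxy)-3-hydroxy-2-(3,4-bis{[(2,2,2-trichloroethoxy)sulfonyl]oxy}phenyl)-4H-chromen-4-one, via 2-hydroxy-1,3-diketone 8 (not isolated)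
Conditions: 3 (1.3 equiv), 2-(pentafluorophenyl)-6,7-dihydro-5H-pyrrolo[2,1-c][1,2,4]triazol-2-ium BF4 (15 mol %), i-Pr2NEt (30 mol %), 4 Å MS, THF, Ar, 23 °C, 7 added over 4 h; then TsOH·H2O (50 mol %), 45 °C
Reagents that add atoms: none
Why: Proposed new method: the carbene adds to the unhindered, electron-poor aldehyde 3 and a proton shift gives the Breslow enaminol, an aroyl anion equivalent that attacks the most electrophilic carbonyl present, the formyl carbon of glyoxal 7, so two aldehyde carbons are joined as the C2–C3 bond of 8 (the reverse pairing, with the glyoxal as donor, gives an ene-diol tautomer of 8 and therefore converges), after which the chelated phenol closes onto the new aryl ketone and acid-catalysed loss of water to the aromatic 4-pyranone makes the reversible benzoin step irreversible; the closest known reaction types are the triazolium-catalysed chemoselective cross-benzoin of aromatic aldehydes with α-keto esters and other activated carbonyls, the intramolecular aldehyde–ketone benzoin route to 3-hydroxychroman-4-ones, and the cyclodehydration of 2-hydroxy-1,3-diketones in classical flavonol syntheses; the carbinol centre of 8 is racemic and is erased on dehydration.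

Step 5
Reactants: 9 5,7-bis(benzyloxy)-3-hydroxy-2-(3,4-bis{[(2,2,2-trichloroethoxy)sulfonyl]oxy}phenyl)-4H-chromen-4-one
Product: 11 quercetin 3',4'-bis(hydrogen sulfate), via diammonium disulfate salt 10 (not isolated)
Conditions: 10% Pd/C, HCO2NH4 (12 equiv), MeOH/THF 3:1, 23 °C; filter; C18 plug (H2O → 30% MeOH); sulfonic acid cation-exchange resin (H+ form), H2O, 4 °C; freeze-dry, store cold
Reagents that add atoms: ammonium formate, [NH4+].[O-]C=O (supplies only the NH4+ counter-ions of 10; none of its heavy atoms remain in 11)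
Why: Catalytic transfer hydrogenolysis cleaves both aryl benzyl ethers, and the same Pd/formate couple reduces a C–Cl bond of each trichloroethyl group and triggers β-fragmentation to the sulfate monoester anion (the known deprotection of aryl TCE sulfates, including flavonoid catechol bis-sulfates), while the flavonol C2=C3 bond and the aryl–O–S bonds are inert and proton exchange on the resin gives the acid form drawn.

## Compound list
1 | 3,4-dihydroxybenzaldehyde (protocatechualdehyde) | O=Cc1ccc(O)c(O)c1 | starting material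
2 | 2,2,2-trichloroethyl chlorosulfate | ClS(=O)(=O)OCC(Cl)(Cl)Cl | starting material
3 | 3,4-bis{[(2,2,2-trichloroethoxy)sulfonyl]oxy}benzaldehyde | O=Cc1ccc(OS(=O)(=O)OCC(Cl)(Cl)Cl)c(OS(=O)(=O)OCC(Cl)(Cl)Cl)c1 | intermediate
4 | 2',4',6'-trihydroxyacetophenone (phloroacetophenone) | CC(=O)c1c(O)cc(O)cc1O | starting material
5 | benzyl bromide | BrCc1ccccc1 | starting material
6 | 1-[2,4-bis(benzyloxy)-6-hydroxyphenyl]ethan-1-one | CC(=O)c1c(O)cc(OCc2ccccc2)cc1OCc1ccccc1 | intermediate
7 | 2-[2,4-bis(benzyloxy)-6-hydroxyphenyl]-2-oxoacetaldehyde | O=CC(=O)c1c(O)cc(OCc2ccccc2)cc1OCc1ccccc1 | intermediate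
8 | 1-[2,4-bis(benzyloxy)-6-hydroxyphenyl]-2-hydroxy-3-(3,4-bis{[(2,2,2-trichloroethoxy)sulfonyl]oxy}phenyl)propane-1,3-dione (racemic, not isolated) | O=C(c1c(O)cc(OCc2ccccc2)cc1OCc1ccccc1)C(O)C(=O)c1ccc(OS(=O)(=O)OCC(Cl)(Cl)Cl)c(OS(=O)(=O)OCC(Cl)(Cl)Cl)c1 | intermediate
9 | 5,7-bis(benzyloxy)-3-hydroxy-2-(3,4-bis{[(2,2,2-trichloroethoxy)sulfonyl]oxy}phenyl)-4H-chromen-4-one | O=c1c(O)c(-c2ccc(OS(=O)(=O)OCC(Cl)(Cl)Cl)c(OS(=O)(=O)OCC(Cl)(Cl)Cl)c2)oc2cc(OCc3ccccc3)cc(OCc3ccccc3)c12 | intermediate
10 | diammonium 4-(3,5,7-trihydroxy-4-oxo-4H-chromen-2-yl)-1,2-phenylene bis(sulfate) (not isolated) | [NH4+].[NH4+].O=c1c(O)c(-c2ccc(OS(=O)(=O)[O-])c(OS(=O)(=O)[O-])c2)oc2cc(O)cc(O)c12 | intermediate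
11 | quercetin 3',4'-bis(hydrogen sulfate), CNP0396186.0 (achiral) | O=c1c(O)c(-c2ccc(OS(=O)(=O)O)c(OS(=O)(=O)O)c2)oc2cc(O)cc(O)c12 | target

## Count and risks
Total steps: 5 (convergent). Longest linear sequence: 4 steps (4 → 6 → 7 → 9 → 11).

**Step 4** is the most likely to fail. The carbene could attack a sulfate diester. Base could isomerise 7 to the 3-hydroxybenzofuran-2-one lactone. Homo-benzoin of 3 could also win. The fallback sets out from 3 and 6 and comes back to the route at 9 (passing through 8). It replaces the catalytic acyl anion by an ester that is moved from oxygen to carbon.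
- Aldehyde 3 is oxidised (NaClO2, NaH2PO4, 2-methyl-2-butene, t-BuOH/H2O) to 3,4-bis{[(2,2,2-trichloroethoxy)sulfonyl]oxy}benzoic acid F1.
- Ketone 6 is α-brominated with CuBr2 (EtOAc/CHCl3, reflux) to 2-bromo-1-[2,4-bis(benzyloxy)-6-hydroxyphenyl]ethan-1-one F2.
- The two are joined (KHCO3, acetone, 23 °C) to give the phenacyl ester 2-[2,4-bis(benzyloxy)-6-hydroxyphenyl]-2-oxoethyl 3,4-bis{[(2,2,2-trichloroethoxy)sulfonyl]oxy}benzoate F3. The acid is kept in slight excess over the base, so the chelated phenol stays protonated and does not close to the coumaranone.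
- K2CO3 in pyridine at 50 °C then drives a Baker–Venkataraman-type O→C acyl transfer to 8. An AcOH quench cyclodehydrates 8 to 9.

**Step 5** is second. TCE cleavage can stall at the dichloroethyl ester, chloride can poison the palladium, and sulfate can be lost if the acid form is handled warm. The fallback sets out from 9 and comes back at 10, and it avoids hydrogenolysis altogether.
- BCl3 with pentamethylbenzene as cation scavenger (CH2Cl2, −78 °C) removes both benzyl ethers and gives quercetin 3',4'-bis(2,2,2-trichloroethyl sulfate) F4.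
- Zinc dust with HCO2NH4 in MeOH at 23 °C brings about two-electron reductive fragmentation of both TCE groups to salt 10. This is carried through the same ion exchange to 11.

**Step 3** is third. SeO2 can attack the very electron-rich ring or over-oxidise to the arylglyoxylic acid. The fallback sets out from 6 and comes back at 7, and it goes through a nitrogen ylide instead of direct C–H oxidation.
- The Ortoleva–King reaction (I2, pyridine, 90 °C) gives 1-{2-[2,4-bis(benzyloxy)-6-hydroxyphenyl]-2-oxoethyl}pyridinium iodide F5.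
- Kröhnke condensation with 4-nitroso-N,N-dimethylaniline (aq NaOH/EtOH, 0 °C) gives the (Z)-C-aroyl-N-[4-(dimethylamino)phenyl]nitrone F6.
- Cold 2 M H2SO4/Et2O hydrolyses F6 to glyoxal 7.

## Further compounds
F1 | step 4 | 3,4-bis{[(2,2,2-trichloroethoxy)sulfonyl]oxy}benzoic acid | O=C(O)c1ccc(OS(=O)(=O)OCC(Cl)(Cl)Cl)c(OS(=O)(=O)OCC(Cl)(Cl)Cl)c1
F2 | step 4 | 2-bromo-1-[2,4-bis(benzyloxy)-6-hydroxyphenyl]ethan-1-one | O=C(CBr)c1c(O)cc(OCc2ccccc2)cc1OCc1ccccc1
F3 | step 4 | 2-[2,4-bis(benzyloxy)-6-hydroxyphenyl]-2-oxoethyl 3,4-bis{[(2,2,2-trichloroethoxy)sulfonyl]oxy}benzoate | O=C(COC(=O)c1ccc(OS(=O)(=O)OCC(Cl)(Cl)Cl)c(OS(=O)(=O)OCC(Cl)(Cl)Cl)c1)c1c(O)cc(OCc2ccccc2)cc1OCc1ccccc1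
F4 | step 5 | quercetin 3',4'-bis(2,2,2-trichloroethyl sulfate) | O=c1c(O)c(-c2ccc(OS(=O)(=O)OCC(Cl)(Cl)Cl)c(OS(=O)(=O)OCC(Cl)(Cl)Cl)c2)oc2cc(O)cc(O)c12
F5 | step 3 | 1-{2-[2,4-bis(benzyloxy)-6-hydroxyphenyl]-2-oxoethyl}pyridinium iodide | O=C(C[n+]1ccccc1)c1c(O)cc(OCc2ccccc2)cc1OCc1ccccc1.[I-]
F6 | step 3 | (Z)-2-[2,4-bis(benzyloxy)-6-hydroxyphenyl]-N-[4-(dimethylamino)phenyl]-2-oxoethan-1-imine N-oxide (nitrone) | O=C(/C=[N+](\[O-])c1ccc(N(C)C)cc1)c1c(O)cc(OCc2ccccc2)cc1OCc1ccccc1
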